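**Retrosynthetic overview**

1. Ring B is numbered C1 (CH bearing the guaiacyl ring), C2 (CH–CHO), C3 (=C–CH2OH), C4 (=CH), C4a, C8a; ring A is the fused 7-hydroxy-6-methoxybenzene ring. The strategy rests on this feature: if ring A is bonded to C3 instead of C4, then C4 and the hydroxymethyl carbon are two equal CH2–O arms on a quaternary C3 of a five-membered indane.
2. Key disconnection: the C4–C4a bond, made by a 1,2-shift of ring A carbon C4a from C3 to one CH2 arm during buffered acetolysis of gem-bis(mesyloxymethyl)indane 16. This expands the five-membered ring to ring B and leaves C3=C4 with an acetoxymethyl group on C3 (18).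
3. The gem-diol comes from (S)-3-arylindan-1-one 8 by trans C2 hydroxymethylation, one-carbon homologation of the ketone to the aldehyde, and a Tollens aldol/Cannizzaro sequence with formaldehyde.
4. The indanone ring is formed first, by enantioselective reductive Heck cyclisation of 2'-bromochalcone 7, made from the methyl ketone derived from 6-bromovanillin (the aldehyde must first become an acetyl group) and O-benzylvanillin.
5. The phenols are carried as benzyl ethers and freed before the key step. After it, the acetate is exchanged for Troc carbonates so that no base or strong acid is used once the β,γ-unsaturated aldehyde exists. Ring order: five-membered ring (step 5), then ring B (step 12).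

Key step: step 12

Assumption: the sense of induction of the bisphosphine in step 5 is taken by analogy, so the ligand antipode that gives (3S)-8 is the one used; the target is treated as the open hydroxy aldehyde shown, which is in ring–chain equilibrium with its lactol.

**Route**

Step 1
Reactants: 1 6-bromovanillin
Product: 2 4-(benzyloxy)-2-bromo-5-methoxybenzaldehyde
Conditions: BnBr, K2CO3, DMF, rt
Reagents that add atoms: benzyl bromide, BrCc1ccccc1
Why: Williamson etherification of the acidic para-formyl phenol should be clean, and the benzyl ether survives every basic, acidic and organometallic step up to the mesylate and is removed by hydrogenolysis before any alkene is present.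

Step 2
Reactants: 2 4-(benzyloxy)-2-bromo-5-methoxybenzaldehyde
Product: 3 1-[4-(benzyloxy)-2-bromo-5-methoxyphenyl]ethan-1-ol (racemic)
Conditions: MeMgBr, THF, 0 °C; aq. NH4Cl
Reagents that add atoms: methylmagnesium bromide, C[Mg]Br
Why: Grignard addition to the aryl aldehyde is fast at 0 °C, where the aryl bromide is inert, and the racemic carbinol centre is removed in step 3.

Step 3
Reactants: 3 1-[4-(benzyloxy)-2-bromo-5-methoxyphenyl]ethan-1-ol
Product: 4 1-[4-(benzyloxy)-2-bromo-5-methoxyphenyl]ethan-1-one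
Conditions: MnO2 (activated), CH2Cl2, rt
Reagents that add atoms: none
Why: MnO2 oxidation of the electron-rich benzylic alcohol to the aryl methyl ketone leaves the aryl bromide and the benzyl ether untouched.

Step 4
Reactants: 4 1-[4-(benzyloxy)-2-bromo-5-methoxyphenyl]ethan-1-one; 5 4-(benzyloxy)-3-methoxybenzaldehyde (O-benzylvanillin)
Product: 7 (E)-1-[4-(benzyloxy)-2-bromo-5-methoxyphenyl]-3-[4-(benzyloxy)-3-methoxyphenyl]prop-2-en-1-one, via aldol adduct 6 (not isolated)
Conditions: NaOH, EtOH/THF, rt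
Reagents that add atoms: none
Why: Claisen–Schmidt condensation of the methyl ketone with the non-enolisable aldehyde, with E1cB dehydration of the aldol adduct, should give the thermodynamically favoured E enone.

Step 5
Reactants: 7 (E)-2'-bromochalcone
Product: 8 (3S)-5-(benzyloxy)-3-[4-(benzyloxy)-3-methoxyphenyl]-6-methoxy-2,3-dihydro-1H-inden-1-one
Conditions: Pd(OAc)2 (5 mol%), (R)-3,5-Xyl-MeO-BIPHEP (6 mol%), HCO2Na, DMF, 80 °C
Reagents that add atoms: none
Why: Enantioselective intramolecular reductive Heck cyclisation, a known route from 2'-halochalcones to 3-arylindanones: oxidative addition of C–Br to zerovalent palladium, 5-exo carbopalladation of the enone β-carbon under control of the chiral bisphosphine (this sets C3), and reduction of the palladium enolate by formate-derived hydride.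

Step 6
Reactants: 8 (3S)-3-arylindan-1-one
Product: 9 (2S,3S)-5-(benzyloxy)-3-[4-(benzyloxy)-3-methoxyphenyl]-2-(hydroxymethyl)-6-methoxy-2,3-dihydro-1H-inden-1-one
Conditions: LiN(SiMe3)2, THF, −78 °C; CH2O (monomer from paraformaldehyde, THF), −78 to −40 °C; aq. NH4Cl
Reagents that add atoms: formaldehyde, C=O
Why: Aldol hydroxymethylation of the kinetic lithium enolate, in which formaldehyde approaches C2 anti to the C3 aryl group and the epimerisable α-centre also prefers that arrangement, should give the 2,3-trans (2S) isomer.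

Step 7
Reactants: 9 (2S,3S)-2-(hydroxymethyl)indanone
Product: 10 (2S,3S)-5-(benzyloxy)-3-[4-(benzyloxy)-3-methoxyphenyl]-2-{[(tert-butyldiphenylsilyl)oxy]methyl}-6-methoxy-2,3-dihydro-1H-inden-1-one
Conditions: TBDPSCl, imidazole, CH2Cl2, 0 °C to rt
Reagents that add atoms: tert-butyl(chloro)diphenylsilane, CC(C)(C)[Si](Cl)(c1ccccc1)c1ccccc1
Why: Silylation of the primary alcohol blocks retro-aldol and dehydration of the β-hydroxy ketone and gives an ether that should tolerate aqueous acid, KOH and hot buffered acetic acid.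

Step 8
Reactants: 10 (2S,3S)-2-(silyloxymethyl)indanone
Product: 12 (2R,3S)-5-(benzyloxy)-3-[4-(benzyloxy)-3-methoxyphenyl]-2-{[(tert-butyldiphenylsilyl)oxy]methyl}-6-methoxy-2,3-dihydro-1H-indene-1-carbaldehyde (C1 epimers), via methyl enol ether 11 (not isolated)
Conditions: Ph3P(CH2OMe)Cl, KN(SiMe3)2, THF, 0 °C to rt; then 2 M aq. HCl, THF, rt
Reagents that add atoms: (methoxymethyl)triphenylphosphonium chloride, COC[P+](c1ccccc1)(c1ccccc1)c1ccccc1.[Cl-]; water, O
Why: Wittig methoxymethylenation of the ketone and acid hydrolysis of the enol ether give the homologous aldehyde, an excess of the small ylide is used because the aryl ketone is hindered, and the C1 epimer mixture is of no consequence because C1 becomes an achiral quaternary carbon in step 9.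

Step 9
Reactants: 12 (2R,3S)-indane-1-carbaldehyde
Product: 14 [(2R,3S)-5-(benzyloxy)-3-[4-(benzyloxy)-3-methoxyphenyl]-2-{[(tert-butyldiphenylsilyl)oxy]methyl}-6-methoxy-2,3-dihydro-1H-indene-1,1-diyl]dimethanol, via hydroxymethyl aldehyde 13 (not isolated)
Conditions: 37% aq. CH2O (excess), KOH, MeOH/THF, rt
Reagents that add atoms: formaldehyde, C=O
Why: Tollens condensation, in which aldol addition of the α-aryl aldehyde enolate to formaldehyde gives non-enolisable 13 and a crossed Cannizzaro reaction with more formaldehyde reduces it to the 1,3-diol, while C2 and C3 carry no acidic hydrogen and are untouched.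

Step 10
Reactants: 14 indane-1,1-diyldimethanol
Product: 15 [(2R,3S)-5-(benzyloxy)-3-[4-(benzyloxy)-3-methoxyphenyl]-2-{[(tert-butyldiphenylsilyl)oxy]methyl}-6-methoxy-2,3-dihydro-1H-indene-1,1-diyl]dimethanediyl dimethanesulfonate
Conditions: MsCl, Et3N, CH2Cl2, 0 °C
Reagents that add atoms: methanesulfonyl chloride, CS(Cl)(=O)=O
Why: Sulfonylation of both neopentyl primary alcohols through sulfene is fast at 0 °C, and neopentyl mesylates do not undergo substitution without aryl assistance.

Step 11
Reactants: 15 bis-benzyl bis-mesylate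
Product: 16 [(2R,3S)-2-{[(tert-butyldiphenylsilyl)oxy]methyl}-5-hydroxy-3-(4-hydroxy-3-methoxyphenyl)-6-methoxy-2,3-dihydro-1H-indene-1,1-diyl]dimethanediyl dimethanesulfonate
Conditions: H2 (1 atm), 10% Pd/C, EtOAc/EtOH, rt
Reagents that add atoms: none
Why: Hydrogenolysis of the two aryl benzyl ethers is placed here because no alkene or aldehyde is present yet, and it frees the ring A hydroxyl para to the ring carbon that migrates in step 12 while mesylates and silyl ether are inert.

Step 12
Reactants: 16 bis-phenol bis-mesylate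
Product: 18 (1S,2R)-3-(acetoxymethyl)-2-{[(tert-butyldiphenylsilyl)oxy]methyl}-1-(4-hydroxy-3-methoxyphenyl)-6-methoxy-1,2-dihydronaphthalen-7-ol (target numbering), via allylic mesylate 17 (not isolated)
Conditions: NaOAc (4 equiv), AcOH (0.02 M), 80 °C, N2
Reagents that add atoms: acetic acid, CC(=O)O; sodium acetate, CC(=O)[O-].[Na+]
Why: Ionisation of either CH2–OMs bond is assisted by ring A carbon C4a, whose para C7 hydroxyl stabilises the bridged phenonium ion; opening of the old C3–C4a bond moves ring A onto the former CH2 (now C4) and leaves a tertiary cation at C3, which loses a C4 proton, directly or after a 1,2-hydride shift from C4, to give 17, whose remaining mesylate is now allylic and is exchanged for acetate to give 18. The closest known reaction type is the neophyl (Wagner–Meerwein) aryl shift in sulfonate acetolysis, as in the ring enlargement of 9-fluorenylmethyl and 1-indanylmethyl derivatives to phenanthrenes and dihydronaphthalenes. Ring B is closed by ring expansion: 3-exo attack of C4a on the CH2 carbon, then cleavage of the internal cyclopropane bond, inserts that carbon between C3 and C4a of the five-membered ring. No stereocentre is formed, and C1 and C2 take no part in the cationic events. The step needs aryl migration over C2 migration (π participation of the electron-rich ring, whereas the in-plane C3–C2 bond gains no benzylic help), opening of the bridged ion toward tertiary C3 instead of acetate capture at CH2 (a monoacetate formed that way still has the second mesylate and can re-enter), and proton loss from C4 instead of C2 (conjugation of the new alkene with ring A). Capture of the cations by the silyl ether oxygen is held back by the bulky TBDPS group, high dilution and the acetate buffer.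

Step 13
Reactants: 18 allylic acetate
Product: 19 (1S,2R)-2-{[(tert-butyldiphenylsilyl)oxy]methyl}-3-(hydroxymethyl)-1-(4-hydroxy-3-methoxyphenyl)-6-methoxy-1,2-dihydronaphthalen-7-ol
Conditions: iBu2AlH, CH2Cl2, −78 °C; aq. potassium sodium tartrate
Reagents that add atoms: none
Why: Reductive cleavage of the acetate at low temperature avoids the alkoxide conditions under which this para-hydroxycinnamyl-type acetate would ionise to a quinone methide, and the silyl ether and both stereocentres are unaffected.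

Step 14
Reactants: 19 bis-phenol allylic alcohol
Product: 20 tris(2,2,2-trichloroethyl carbonate) of 19 (both phenols and the allylic alcohol; 1S,2R)
Conditions: Cl3CCH2OCOCl, pyridine, CH2Cl2, 0 °C
Reagents that add atoms: 2,2,2-trichloroethyl chloroformate, ClC(=O)OCC(Cl)(Cl)Cl
Why: Acylation of the two phenols and the primary allylic alcohol gives carbonates that are stable to fluoride and to Dess–Martin oxidation and are later removed by zinc without base.

Step 15
Reactants: 20 tris-carbonate silyl ether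
Product: 21 (1S,2R)-2-(hydroxymethyl) tris-carbonate
Conditions: HF·pyridine, pyridine, THF, 0 °C to rt
Reagents that add atoms: none
Why: Fluoride-mediated desilylation cleaves the primary TBDPS ether, while the trichloroethyl carbonates, which are base-labile but stable to acidic fluoride, remain.

Step 16
Reactants: 21 primary alcohol
Product: 22 (1S,2R)-2-formyl tris-carbonate
Conditions: Dess–Martin periodinane, NaHCO3, CH2Cl2, 0 °C to rt
Reagents that add atoms: none
Why: Dess–Martin oxidation under bicarbonate buffer gives the aldehyde without over-oxidation, and the non-basic medium should neither epimerise C2 nor move the C3=C4 double bond into conjugation.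

Step 17
Reactants: 22 aldehyde tris-carbonate
Product: 23 CNP0591394.1, (1S,2R)-7-hydroxy-3-(hydroxymethyl)-1-(4-hydroxy-3-methoxyphenyl)-6-methoxy-1,2-dihydronaphthalene-2-carbaldehyde
Conditions: Zn dust, AcOH, THF, 0 °C to rt
Reagents that add atoms: none
Why: Reductive β-elimination of the three Troc groups by zinc releases carbonic half-esters that lose CO2, which frees both phenols and the allylic alcohol in a weakly acidic medium that should leave the α-stereocentre of the β,γ-unsaturated aldehyde intact.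

**Compound list**

1 | 6-bromovanillin (2-bromo-4-hydroxy-5-methoxybenzaldehyde) | O=Cc1cc(OC)c(O)cc1Br | starting material
2 | 4-(benzyloxy)-2-bromo-5-methoxybenzaldehyde | O=Cc1cc(OC)c(OCc2ccccc2)cc1Br | intermediate
3 | 1-[4-(benzyloxy)-2-bromo-5-methoxyphenyl]ethan-1-ol (racemic) | CC(O)c1cc(OC)c(OCc2ccccc2)cc1Br | intermediate
4 | 1-[4-(benzyloxy)-2-bromo-5-methoxyphenyl]ethan-1-one | CC(=O)c1cc(OC)c(OCc2ccccc2)cc1Br | intermediate
5 | 4-(benzyloxy)-3-methoxybenzaldehyde (O-benzylvanillin) | COc1cc(C=O)ccc1OCc1ccccc1 | starting material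
6 | aldol adduct, 1-[4-(benzyloxy)-2-bromo-5-methoxyphenyl]-3-[4-(benzyloxy)-3-methoxyphenyl]-3-hydroxypropan-1-one (not isolated) | COc1cc(C(O)CC(=O)c2cc(OC)c(OCc3ccccc3)cc2Br)ccc1OCc1ccccc1 | intermediate
7 | (E)-1-[4-(benzyloxy)-2-bromo-5-methoxyphenyl]-3-[4-(benzyloxy)-3-methoxyphenyl]prop-2-en-1-one | COc1cc(/C=C/C(=O)c2cc(OC)c(OCc3ccccc3)cc2Br)ccc1OCc1ccccc1 | intermediate
8 | (3S)-5-(benzyloxy)-3-[4-(benzyloxy)-3-methoxyphenyl]-6-methoxy-2,3-dihydro-1H-inden-1-one | COc1cc([C@H]2c3cc(OCc4ccccc4)c(OC)cc3C(=O)C2)ccc1OCc1ccccc1 | intermediate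
9 | (2S,3S)-5-(benzyloxy)-3-[4-(benzyloxy)-3-methoxyphenyl]-2-(hydroxymethyl)-6-methoxy-2,3-dihydro-1H-inden-1-one (2,3-trans) | COc1cc([C@H]2c3cc(OCc4ccccc4)c(OC)cc3C(=O)[C@@H]2CO)ccc1OCc1ccccc1 | intermediate
10 | (2S,3S)-5-(benzyloxy)-3-[4-(benzyloxy)-3-methoxyphenyl]-2-{[(tert-butyldiphenylsilyl)oxy]methyl}-6-methoxy-2,3-dihydro-1H-inden-1-one | COc1cc([C@H]2c3cc(OCc4ccccc4)c(OC)cc3C(=O)[C@@H]2CO[Si](c5ccccc5)(c6ccccc6)C(C)(C)C)ccc1OCc7ccccc7 | intermediate
11 | (2R,3S)-1-(methoxymethylidene) analogue of 10, E/Z mixture (not isolated) | COc1cc([C@H]2c3cc(OCc4ccccc4)c(OC)cc3C(=COC)[C@@H]2CO[Si](c5ccccc5)(c6ccccc6)C(C)(C)C)ccc1OCc7ccccc7 | intermediate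
12 | (2R,3S)-5-(benzyloxy)-3-[4-(benzyloxy)-3-methoxyphenyl]-2-{[(tert-butyldiphenylsilyl)oxy]methyl}-6-methoxy-2,3-dihydro-1H-indene-1-carbaldehyde (C1 epimers) | COc1cc([C@H]2c3cc(OCc4ccccc4)c(OC)cc3C(C=O)[C@@H]2CO[Si](c5ccccc5)(c6ccccc6)C(C)(C)C)ccc1OCc7ccccc7 | intermediate
13 | (2R,3S)-1-(hydroxymethyl) derivative of aldehyde 12, C1 epimers (not isolated) | COc1cc([C@H]2c3cc(OCc4ccccc4)c(OC)cc3C(C=O)(CO)[C@@H]2CO[Si](c5ccccc5)(c6ccccc6)C(C)(C)C)ccc1OCc7ccccc7 | intermediate
14 | [(2R,3S)-5-(benzyloxy)-3-[4-(benzyloxy)-3-methoxyphenyl]-2-{[(tert-butyldiphenylsilyl)oxy]methyl}-6-methoxy-2,3-dihydro-1H-indene-1,1-diyl]dimethanol | COc1cc([C@H]2c3cc(OCc4ccccc4)c(OC)cc3C(CO)(CO)[C@@H]2CO[Si](c5ccccc5)(c6ccccc6)C(C)(C)C)ccc1OCc7ccccc7 | intermediate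
15 | bis(methanesulfonate) of diol 14 (2R,3S) | COc1cc([C@H]2c3cc(OCc4ccccc4)c(OC)cc3C(COS(C)(=O)=O)(COS(C)(=O)=O)[C@@H]2CO[Si](c5ccccc5)(c6ccccc6)C(C)(C)C)ccc1OCc7ccccc7 | intermediate
16 | [(2R,3S)-2-{[(tert-butyldiphenylsilyl)oxy]methyl}-5-hydroxy-3-(4-hydroxy-3-methoxyphenyl)-6-methoxy-2,3-dihydro-1H-indene-1,1-diyl]dimethanediyl dimethanesulfonate (key-step precursor) | COc1cc([C@H]2c3cc(O)c(OC)cc3C(COS(C)(=O)=O)(COS(C)(=O)=O)[C@@H]2CO[Si](c5ccccc5)(c6ccccc6)C(C)(C)C)ccc1O | intermediate
17 | (1S,2R)-2-{[(tert-butyldiphenylsilyl)oxy]methyl}-1-(4-hydroxy-3-methoxyphenyl)-6-methoxy-3-[(methanesulfonyloxy)methyl]-1,2-dihydronaphthalen-7-ol (not isolated) | COc1cc([C@H]2c3cc(O)c(OC)cc3C=C(COS(C)(=O)=O)[C@@H]2CO[Si](c5ccccc5)(c6ccccc6)C(C)(C)C)ccc1O | intermediate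
18 | (1S,2R)-3-(acetoxymethyl)-2-{[(tert-butyldiphenylsilyl)oxy]methyl}-1-(4-hydroxy-3-methoxyphenyl)-6-methoxy-1,2-dihydronaphthalen-7-ol (key-step product) | COc1cc([C@H]2c3cc(O)c(OC)cc3C=C(COC(C)=O)[C@@H]2CO[Si](c5ccccc5)(c6ccccc6)C(C)(C)C)ccc1O | intermediate
19 | (1S,2R)-2-{[(tert-butyldiphenylsilyl)oxy]methyl}-3-(hydroxymethyl)-1-(4-hydroxy-3-methoxyphenyl)-6-methoxy-1,2-dihydronaphthalen-7-ol | COc1cc([C@H]2c3cc(O)c(OC)cc3C=C(CO)[C@@H]2CO[Si](c5ccccc5)(c6ccccc6)C(C)(C)C)ccc1O | intermediate
20 | tris(2,2,2-trichloroethyl carbonate) of 19 (1S,2R) | COc1cc([C@H]2c3cc(OC(=O)OCC(Cl)(Cl)Cl)c(OC)cc3C=C(COC(=O)OCC(Cl)(Cl)Cl)[C@@H]2CO[Si](c5ccccc5)(c6ccccc6)C(C)(C)C)ccc1OC(=O)OCC(Cl)(Cl)Cl | intermediate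
21 | (1S,2R)-2-(hydroxymethyl) tris-carbonate | COc1cc([C@H]2c3cc(OC(=O)OCC(Cl)(Cl)Cl)c(OC)cc3C=C(COC(=O)OCC(Cl)(Cl)Cl)[C@@H]2CO)ccc1OC(=O)OCC(Cl)(Cl)Cl | intermediate
22 | (1S,2R)-2-formyl tris-carbonate | COc1cc([C@H]2c3cc(OC(=O)OCC(Cl)(Cl)Cl)c(OC)cc3C=C(COC(=O)OCC(Cl)(Cl)Cl)[C@@H]2C=O)ccc1OC(=O)OCC(Cl)(Cl)Cl | intermediate
23 | CNP0591394.1, (1S,2R)-7-hydroxy-3-(hydroxymethyl)-1-(4-hydroxy-3-methoxyphenyl)-6-methoxy-1,2-dihydronaphthalene-2-carbaldehyde | COc1cc([C@H]2c3cc(O)c(OC)cc3C=C(CO)[C@@H]2C=O)ccc1O | target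

**Step count**

Total: 17 steps. Longest linear sequence: 17 steps (from 1; 5 is a purchased coupling partner).

**Steps most likely to fail**

Step 12. Three processes may divert the reaction. The bridged ion may be captured by acetate at the CH2 carbon instead of opening toward C3, which gives unrearranged acetoxymethyl indanes. C2 may migrate in place of ring A. The silyl ether oxygen may trap a cation with loss of silicon to give a cyclic ether. The fallback sets out from 10 and returns at 19; it expands the ring at the ketone stage. Lewis-acid-promoted diazo homologation of 10 (TMSCHN2, BF3·OEt2, CH2Cl2, −78 °C, aryl migration) should give the 2-tetralone-type ketone F1. Hydrogenolysis (H2, 10% Pd/C, EtOAc) gives the bis-phenol ketone F2. Silylation (TBSCl, imidazole, DMF) gives the bis(aryl TBS ether) F3. Enolisation toward the benzylic CH2 and triflation (KN(SiMe3)2, PhNTf2, THF, −78 °C) gives the enol triflate F4. Stille hydroxymethylation (Bu3SnCH2OH, Pd(PPh3)4, LiCl, dioxane, 90 °C) gives the allylic alcohol F5. Cleavage of the two aryl silyl ethers (K2CO3, MeOH, rt) gives 19.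

Step 8. The basic ylide may enolise the hindered, electron-rich aryl ketone faster than it adds, and the enolate may then expel silanolate (E1cB) to give a 2-methylene indanone. The fallback sets out from 10 and returns at 12. Non-basic methylenation (Cp2TiMe2, toluene, 65 °C) gives the 1-methylene indane F6. Hydroboration and oxidation (9-BBN, THF; then NaBO3·4H2O) gives the primary alcohol F7 as C1 epimers. Dess–Martin oxidation gives 12.

Step 5. Carbopalladation may run through a neutral, phosphine-dissociated palladium bromide complex and erode the enantioselectivity, and formate may reduce the C–Br bond or the enone before cyclisation. The fallback sets out from 7 and returns at 8. Miyaura borylation (B2pin2, Pd(dppf)Cl2, KOAc, dioxane, 80 °C) gives the aryl boronate chalcone F8. Rhodium-catalysed asymmetric intramolecular 1,4-addition ([RhCl(cod)]2, (R)-BINAP or its antipode, aq. K3PO4, dioxane, 60 °C) gives 8.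

**Further compounds**

F1 | step 12 | (1S,2S; target numbering) 7-(benzyloxy)-1-[4-(benzyloxy)-3-methoxyphenyl]-2-{[(tert-butyldiphenylsilyl)oxy]methyl}-6-methoxy-1,4-dihydronaphthalen-3(2H)-one | COc1cc([C@H]2c3cc(OCc4ccccc4)c(OC)cc3CC(=O)[C@@H]2CO[Si](c5ccccc5)(c6ccccc6)C(C)(C)C)ccc1OCc7ccccc7
F2 | step 12 | bis-phenol ketone from F1 | COc1cc([C@H]2c3cc(O)c(OC)cc3CC(=O)[C@@H]2CO[Si](c5ccccc5)(c6ccccc6)C(C)(C)C)ccc1O
F3 | step 12 | bis(aryl tert-butyldimethylsilyl ether) of F2 | COc1cc([C@H]2c3cc(O[Si](C)(C)C(C)(C)C)c(OC)cc3CC(=O)[C@@H]2CO[Si](c5ccccc5)(c6ccccc6)C(C)(C)C)ccc1O[Si](C)(C)C(C)(C)C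
F4 | step 12 | C3=C4 enol triflate of F3 | COc1cc([C@H]2c3cc(O[Si](C)(C)C(C)(C)C)c(OC)cc3C=C(OS(=O)(=O)C(F)(F)F)[C@@H]2CO[Si](c5ccccc5)(c6ccccc6)C(C)(C)C)ccc1O[Si](C)(C)C(C)(C)C
F5 | step 12 | (1S,2R) 3-(hydroxymethyl)-1,2-dihydronaphthalene with two aryl TBS ethers | COc1cc([C@H]2c3cc(O[Si](C)(C)C(C)(C)C)c(OC)cc3C=C(CO)[C@@H]2CO[Si](c5ccccc5)(c6ccccc6)C(C)(C)C)ccc1O[Si](C)(C)C(C)(C)C
F6 | step 8 | (2R,3S)-1-methylidene analogue of 10 | COc1cc([C@H]2c3cc(OCc4ccccc4)c(OC)cc3C(=C)[C@@H]2CO[Si](c5ccccc5)(c6ccccc6)C(C)(C)C)ccc1OCc7ccccc7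
F7 | step 8 | (2R,3S)-1-(hydroxymethyl)indane, C1 epimers | COc1cc([C@H]2c3cc(OCc4ccccc4)c(OC)cc3C(CO)[C@@H]2CO[Si](c5ccccc5)(c6ccccc6)C(C)(C)C)ccc1OCc7ccccc7
F8 | step 5 | (E)-chalcone with a pinacol boronate in place of bromine | COc1cc(/C=C/C(=O)c2cc(OC)c(OCc3ccccc3)cc2B4OC(C)(C)C(C)(C)O4)ccc1OCc1ccccc1
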